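**Plan**

1. Retrosynthesis: cut the angelate C–O bond, then C7–C11 (aldol with acetone), then the two C–O bonds of the 3α,4α-diol (osmylation of C3=C4). Ring A is then cut at C1–C2 and C4–C5, leaving a ring B cyclohexene and a (Z)-3-bromobut-2-enyl unit.
2. Forward: ring B comes from 3-methylcyclohex-2-enone. Ring A is closed onto it in one palladium-catalysed domino: nitronate allylation makes C1–C2 and a 6-exo Heck cyclisation makes C4–C5. The diene ketone is then adjusted and oxygenated.
3. Enabling feature: the nitromethyl carbon C1 on the quaternary C10 is a soft carbon nucleophile, and the C5=C6 alkene of ring B sits on the other side of C10. C1 and C5 therefore form a 1,3-pair that a unit with an allylic carbonate at C2 and a vinyl bromide at C4 can bridge to give the six-membered ring A.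
4. Stereochemistry: C10 comes from a catalytic asymmetric Michael addition. C3 and C4 come from syn-dihydroxylation of the 3,5-diene on the α-face, opposite the axial C10 methyl. C5 is set last by kinetic γ-protonation of the ring B dienolate, anti to the C4 and C10 methyls. The C1 and C5 centres made in the key step are erased.
5. Helpers: the nitro group on C1 (removed in step 7) and the dioxolane on C8 (removed in step 8).

Key step: step 6

Remark: positions are given in eudesmane numbering (C10 quaternary ring-fusion carbon, C5 ring-fusion CH, C8 ketone carbon, C7 bearing C11); α means the face opposite the C10 methyl.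

**Step 1**
Reactants: 1 3-methylcyclohex-2-en-1-one; 2 nitromethane
Product: 3 (S)-3-methyl-3-(nitromethyl)cyclohexan-1-one
Conditions: CH3NO2 (5 equiv), 9-amino-9-deoxy-epi-cinchona primary amine (10 mol %, the pseudoenantiomer that gives the S product), PhCO2H (20 mol %), THF, 9 kbar, 50 °C
Reagents that add atoms: none
Why: Iminium-activated asymmetric Michael addition of nitromethane to a β,β-disubstituted enone, in which the chiral primary amine shields one face of the iminium ion so that C1 adds to C10 and sets the quaternary centre as S, while high pressure offsets the low reactivity of the β-methyl enone.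

**Step 2**
Reactants: 3 (S)-3-methyl-3-(nitromethyl)cyclohexan-1-one
Product: 4 (S)-5-methyl-5-(nitromethyl)cyclohex-2-en-1-one
Conditions: Pd(OCOCF3)2 (5 mol %), (CH3)2SO (10 mol %), O2 (1 atm), CH3CO2H, 80 °C
Reagents that add atoms: none
Why: Palladium-catalysed aerobic α,β-dehydrogenation (a direct Saegusa–Ito-type oxidation through a divalent palladium enolate and β-hydride elimination) can only occur between C6 and C7 because C10 carries no hydrogen, so a single enone should form.

**Step 3**
Reactants: 4 (S)-5-methyl-5-(nitromethyl)cyclohex-2-en-1-one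
Product: 5 (R)-9-methyl-9-(nitromethyl)-1,4-dioxaspiro[4.5]dec-7-ene
Conditions: HOCH2CH2OH (5 equiv), p-TsOH·H2O (5 mol %), benzene, reflux, Dean–Stark
Reagents that add atoms: ethane-1,2-diol, OCCO
Why: Acid-catalysed dioxolane formation under equilibrating conditions should move the double bond out of conjugation to C5=C6, as in the ketalisation of steroidal 4-en-3-ones, which protects C8 and places the ring alkene at the carbon that must bond to C4.

**Step 4**
Reactants: 6 but-2-yn-1-ol
Product: 8 (Z)-3-bromobut-2-en-1-ol, via sodium alkenylalanate 7 (not isolated)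
Conditions: NaAlH2(OCH2CH2OCH3)2 (1.6 equiv), Et2O, 0 °C to 25 °C; then N-bromosuccinimide, −78 °C
Reagents that add atoms: N-bromosuccinimide, O=C1CCC(=O)N1Br
Why: Hydroxyl-directed anti-hydroalumination of the propargylic alcohol puts aluminium on the methyl-bearing alkene carbon, cis to the CH2O group inside a five-membered alanate ring, and bromodealumination with retention should give the Z vinyl bromide.

**Step 5**
Reactants: 8 (Z)-3-bromobut-2-en-1-ol
Product: 9 (Z)-3-bromobut-2-en-1-yl methyl carbonate
Conditions: ClCO2CH3 (1.2 equiv), pyridine (1.5 equiv), CH2Cl2, 0 °C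
Reagents that add atoms: methyl chloroformate, COC(=O)Cl
Why: Carbonate formation on the primary allylic alcohol gives a leaving group that ionises to a π-allyl complex under neutral conditions and releases its own base.

**Step 6**
Reactants: 5 (R)-9-methyl-9-(nitromethyl)-1,4-dioxaspiro[4.5]dec-7-ene; 9 (Z)-3-bromobut-2-en-1-yl methyl carbonate
Product: 11 (4a'R,8a'R)-5',8a'-dimethyl-8'-nitro-4a',7',8',8a'-tetrahydro-1'H-spiro[[1,3]dioxolane-2,2'-naphthalene] (cis-fused, both epimers at the nitro carbon), via allylated nitro ketal 10 (not isolated)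
Conditions: Pd(OAc)2 (5 mol %), PPh3 (20 mol %), K2CO3 (2.5 equiv), CH3CN, 25 °C until 5 is consumed, then 80 °C
Reagents that add atoms: none
Why: Zerovalent palladium ionises carbonate 9 to a π-allyl complex with loss of CO2, the nitronate of 5 attacks the unsubstituted allyl terminus through C1 to form C1–C2 and give 10 (Tsuji–Trost allylation), and on heating oxidative addition into the vinyl C–Br bond, syn-carbopalladation of C5=C6 to form C4–C5, and syn-β-hydride elimination towards C7 follow (intramolecular Heck reaction). The closest known reaction type is the domino Tsuji–Trost allylation/Heck cyclisation of a nucleophile–alkene pair with a halo-allyl electrophile. Ring A closes in the 6-exo-trig mode, the 7-endo alternative being disfavoured. The new C5 centre is set by syn-insertion on the alkene face reached by the C1 tether (cis fusion expected) and the C1 centre is uncontrolled, but neither matters because C1 loses its nitro group in step 7 and C5 is made planar in step 9 and reset in step 12. The step needs allylation to precede insertion into the C–Br bond, which the temperature staging should secure (carbonate ionisation at 25 °C, vinyl bromide activation only at 80 °C), and it needs the Z geometry to survive so that palladium on C4 is cis to the tether, which attack at the CH2 terminus without σ-bonding at the bromine-bearing carbon should secure. The β,γ-position of the ring alkene, fixed by the dioxolane, leaves a syn hydrogen only on C7, so the new ring B double bond lands next to the masked carbonyl.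

**Step 7**
Reactants: 11 cis-fused nitro diene ketal
Product: 12 (4a'S,8a'R)-5',8a'-dimethyl-4a',7',8',8a'-tetrahydro-1'H-spiro[[1,3]dioxolane-2,2'-naphthalene] (cis-fused)
Conditions: Bu3SnH (4 equiv), AIBN (0.4 equiv in portions), toluene, 110 °C
Reagents that add atoms: none
Why: Radical denitration (the tin radical adds to a nitro oxygen, the C–N bond fragments, and the secondary C1 radical takes hydrogen from Bu3SnH) removes the activating group at the one stage where C5 is sp3, so that no vinyl group on C10 can migrate to the C1 radical.

**Step 8**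
Reactants: 12 cis-fused diene ketal
Product: 13 (4aS,8aR)-5,8a-dimethyl-4a,7,8,8a-tetrahydronaphthalen-2(1H)-one (cis-fused)
Conditions: 1 M HCl, THF, 0 °C to 25 °C
Reagents that add atoms: water, O
Why: Acid hydrolysis of the allylic dioxolane unmasks the C8 ketone already conjugated with C6=C7, and the configuration at C5 is of no consequence because step 9 removes it.

**Step 9**
Reactants: 13 cis-fused dienone
Product: 15 (R)-5,8a-dimethyl-3,7,8,8a-tetrahydronaphthalen-2(1H)-one, via potassium trienolate 14 (not isolated)
Conditions: KOC(CH3)3 (3 equiv), (CH3)3COH/THF, 25 °C; then inverse quench into cold 10% aqueous CH3CO2H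
Reagents that add atoms: none
Why: Deconjugation of an enone through its extended enolate, in which the C5 hydrogen (γ to the carbonyl and allylic to C3=C4) is removed under equilibrating conditions and kinetic protonation at the α-carbon C7 should deliver the 3,5-dien-8-one with C5 sp2.

**Step 10**
Reactants: 15 (R)-5,8a-dimethyl-3,7,8,8a-tetrahydronaphthalen-2(1H)-one; 16 acetone
Product: 18 (8aR)-3-(2-hydroxypropan-2-yl)-5,8a-dimethyl-3,7,8,8a-tetrahydronaphthalen-2(1H)-one (both C3 epimers), via lithium trienolate 17 (not isolated)
Conditions: LiN(iPr)2 (1.1 equiv), THF, −78 °C; then acetone (3 equiv), −78 °C; CH3CO2H quench at −78 °C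
Reagents that add atoms: none
Why: Directed aldol addition, in which the base removes the C7 hydrogen (α to the ketone and allylic, so more acidic and less hindered than C9–H) and the lithium trienolate adds to acetone through its α-carbon, as extended enolates do with carbonyl electrophiles, leaving C5=C6 out of conjugation and a C7 centre that disappears in step 12.

**Step 11**
Reactants: 18 aldol adduct
Product: 19 (5S,6R,8aR)-5,6-dihydroxy-3-(2-hydroxypropan-2-yl)-5,8a-dimethyl-3,5,6,7,8,8a-hexahydronaphthalen-2(1H)-one (both C3 epimers)
Conditions: OsO4 (5 mol %), N-methylmorpholine N-oxide (1.3 equiv), acetone/H2O (8:1), 0 °C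
Reagents that add atoms: OsO4, O=[Os](=O)(=O)=O; N-methylmorpholine N-oxide, C[N+]1([O-])CCOCC1; water, O
Why: Upjohn syn-dihydroxylation should take the trisubstituted C3=C4 bond in preference to C5=C6 (screened by the quaternary C10, the C4 methyl and the C7 substituent) and from the α-face, because the axial C10 methyl covers the β-face of the planar diene, which sets C3 (R) and C4 (S) as the cis-3α,4α-diol.

**Step 12**
Reactants: 19 β,γ-unsaturated triol ketone
Product: 20 (4aR,5S,6R,8aR)-5,6-dihydroxy-3-(2-hydroxypropan-2-yl)-5,8a-dimethyl-4a,5,6,7,8,8a-hexahydronaphthalen-2(1H)-one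
Conditions: DBU (0.1 equiv), CH2Cl2, 0 °C
Reagents that add atoms: none
Why: Base-catalysed conjugation of the β,γ-unsaturated ketone through its dienolate, in which kinetic γ-protonation at C5 should occur on the α-face, anti to the β-methyl groups on C4 and C10 that flank it, giving the trans ring fusion (5α-H), while the product does not re-equilibrate because its γ-hydrogen is far less acidic than the α-hydrogen of 19.

**Step 13**
Reactants: 21 angelic acid; 22 2,4,6-trichlorobenzoyl chloride
Product: 23 (Z)-2-methylbut-2-enoic 2,4,6-trichlorobenzoic anhydride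
Conditions: Et3N (1.1 equiv), toluene, 25 °C; filter, concentrate
Reagents that add atoms: none
Why: Mixed anhydride formation (first stage of a Yamaguchi esterification) activates angelic acid without passing through the acid chloride, which avoids Z to E isomerisation.

**Step 14**
Reactants: 20 triol enone; 23 mixed anhydride
Product: 24 (1S,2R,4aR,8aR)-1-hydroxy-7-(2-hydroxypropan-2-yl)-1,4a-dimethyl-6-oxo-1,2,3,4,4a,5,6,8a-octahydronaphthalen-2-yl (2Z)-2-methylbut-2-enoate
Conditions: 23 (3 equiv), Et3N (3 equiv), toluene, 75 °C
Reagents that add atoms: none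
Why: Yamaguchi-type acyl transfer at the less hindered angeloyl carbonyl of 23, run without a nucleophilic catalyst so that the Z double bond is kept, should acylate only the secondary C3 hydroxyl because the two tertiary hydroxyls are too hindered.

**Compound list**

1 | 3-methylcyclohex-2-en-1-one | CC1=CC(=O)CCC1 | starting material
2 | nitromethane | C[N+](=O)[O-] | starting material
3 | (S)-3-methyl-3-(nitromethyl)cyclohexan-1-one | C[C@@]1(C[N+](=O)[O-])CC(=O)CCC1 | intermediate
4 | (S)-5-methyl-5-(nitromethyl)cyclohex-2-en-1-one | C[C@@]1(C[N+](=O)[O-])CC(=O)C=CC1 | intermediate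
5 | (R)-9-methyl-9-(nitromethyl)-1,4-dioxaspiro[4.5]dec-7-ene | C[C@@]1(C[N+](=O)[O-])CC2(OCCO2)CC=C1 | intermediate
6 | but-2-yn-1-ol | CC#CCO | starting material
7 | sodium 2,2-bis(2-methoxyethoxy)-3-methyl-2,5-dihydro-1,2-oxaluminol-2-uide (cyclic alkenylalanate) | [Na+].COCCO[Al-]1(OCCOC)OCC=C1C | intermediate
8 | (Z)-3-bromobut-2-en-1-ol | C/C(Br)=C/CO | intermediate
9 | (Z)-3-bromobut-2-en-1-yl methyl carbonate | COC(=O)OC/C=C(/C)Br | intermediate
10 | (9R)-9-[(3Z)-4-bromo-1-nitropent-3-en-1-yl]-9-methyl-1,4-dioxaspiro[4.5]dec-7-ene (both epimers at the nitro carbon) | C[C@@]1(C(C/C=C(/C)Br)[N+](=O)[O-])CC2(OCCO2)CC=C1 | intermediate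
11 | (4a'R,8a'R)-5',8a'-dimethyl-8'-nitro-4a',7',8',8a'-tetrahydro-1'H-spiro[[1,3]dioxolane-2,2'-naphthalene] (cis-fused, both epimers at the nitro carbon) | C[C@@]1(C([N+](=O)[O-])CC=C2C)CC3(OCCO3)C=C[C@@H]12 | intermediate
12 | (4a'S,8a'R)-5',8a'-dimethyl-4a',7',8',8a'-tetrahydro-1'H-spiro[[1,3]dioxolane-2,2'-naphthalene] (cis-fused) | C[C@@]1(CCC=C2C)CC3(OCCO3)C=C[C@@H]12 | intermediate
13 | (4aS,8aR)-5,8a-dimethyl-4a,7,8,8a-tetrahydronaphthalen-2(1H)-one (cis-fused) | C[C@@]1(CCC=C2C)CC(=O)C=C[C@@H]12 | intermediate
14 | potassium (R)-5,8a-dimethyl-1,7,8,8a-tetrahydronaphthalen-2-olate | [K+].C[C@]12CCC=C(C)C1=CC=C([O-])C2 | intermediate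
15 | (R)-5,8a-dimethyl-3,7,8,8a-tetrahydronaphthalen-2(1H)-one | C[C@]12CCC=C(C)C1=CCC(=O)C2 | intermediate
16 | acetone | CC(C)=O | starting material
17 | lithium (R)-5,8a-dimethyl-1,7,8,8a-tetrahydronaphthalen-2-olate | [Li+].C[C@]12CCC=C(C)C1=CC=C([O-])C2 | intermediate
18 | (8aR)-3-(2-hydroxypropan-2-yl)-5,8a-dimethyl-3,7,8,8a-tetrahydronaphthalen-2(1H)-one (both C3 epimers) | C[C@]12CCC=C(C)C1=CC(C(C)(C)O)C(=O)C2 | intermediate
19 | (5S,6R,8aR)-5,6-dihydroxy-3-(2-hydroxypropan-2-yl)-5,8a-dimethyl-3,5,6,7,8,8a-hexahydronaphthalen-2(1H)-one (both C3 epimers) | O[C@@H]1CC[C@]2(C)CC(=O)C(C(C)(C)O)C=C2[C@]1(C)O | intermediate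
20 | (4aR,5S,6R,8aR)-5,6-dihydroxy-3-(2-hydroxypropan-2-yl)-5,8a-dimethyl-4a,5,6,7,8,8a-hexahydronaphthalen-2(1H)-one | O[C@@H]1CC[C@]2(C)CC(=O)C(C(C)(C)O)=C[C@H]2[C@]1(C)O | intermediate
21 | angelic acid, (Z)-2-methylbut-2-enoic acid | C/C=C(/C)C(=O)O | starting material
22 | 2,4,6-trichlorobenzoyl chloride | O=C(Cl)c1c(Cl)cc(Cl)cc1Cl | starting material
23 | (Z)-2-methylbut-2-enoic 2,4,6-trichlorobenzoic anhydride | C/C=C(/C)C(=O)OC(=O)c1c(Cl)cc(Cl)cc1Cl | intermediate
24 | (1S,2R,4aR,8aR)-1-hydroxy-7-(2-hydroxypropan-2-yl)-1,4a-dimethyl-6-oxo-1,2,3,4,4a,5,6,8a-octahydronaphthalen-2-yl (2Z)-2-methylbut-2-enoate | C/C=C(/C)C(=O)O[C@@H]1CC[C@]2(C)CC(=O)C(C(C)(C)O)=C[C@H]2[C@]1(C)O | target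

**Totals and risks**

Total step count: 14. Longest linear sequence: 11 steps (steps 1 to 3, 6 to 12 and 14); steps 4, 5 and 13 are side branches.

Step 6. What may go wrong: oxidative addition of palladium into the vinyl bromide before the allylation, loss of the Z geometry in the π-allyl complex, or a second allylation of the nitronate, each of which would stop ring closure. Fallback: the sequence is stopped after the allylation (Pd(PPh3)4, CH3CN, 25 °C) and 10 is isolated. Bu3SnH and AIBN in toluene at 110 °C then generate the C4 vinyl radical, which should close ring A by 6-exo attack on C5 before the slower tin-mediated loss of the nitro group, giving the ring B saturated ketal F1. Aqueous HCl in THF gives the ketone F2. Palladium-catalysed aerobic dehydrogenation under the conditions of step 2, which can again only act between C6 and C7, gives 13 together with its trans-fused 4a-epimer F3. Both give the same trienolate, so the route is rejoined at 13 and continues with step 9.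

Step 7. What may go wrong: slow C–N homolysis of an unactivated secondary nitro group, so that the radical chain is short and hydrostannation of the alkenes competes. Fallback: from 11, a Nef reaction (NaOCH3 in CH3OH, then aqueous TiCl3 buffered with NH4OAc) gives the C1 ketone F4. Condensation with 4-methylbenzenesulfonohydrazide in ethanol gives the tosylhydrazone F5. Reduction with catecholborane in CHCl3 followed by NaOAc·3H2O at reflux gives the methylene compound 12, where the route is rejoined.

Step 11. What may go wrong: competing osmylation of C5=C6, or conjugation of the β,γ-unsaturated ketone before the diol is in place. Fallback: from 18, mCPBA with NaHCO3 in CH2Cl2 at −20 °C should epoxidise the more electron-rich C3=C4 bond on the α-face to the vinyl epoxide F6. Pd(PPh3)4 under CO2 (1 atm) in THF converts it, through a π-allyl complex and double inversion at C4, into the cis cyclic carbonate F7. K2CO3 in methanol at 0 °C cleaves the carbonate and conjugates the enone, rejoining the route at 20.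

**Further compounds**

F1 | step 6 | (8a'R)-5',8a'-dimethyl-3',4',4a',7',8',8a'-hexahydro-1'H-spiro[[1,3]dioxolane-2,2'-naphthalene] (both 4a' epimers) | C[C@@]1(CCC=C2C)CC3(OCCO3)CCC12
F2 | step 6 | (8aR)-5,8a-dimethyl-3,4,4a,7,8,8a-hexahydronaphthalen-2(1H)-one (both 4a epimers) | C[C@@]1(CCC=C2C)CC(=O)CCC12
F3 | step 6 | (4aR,8aR)-5,8a-dimethyl-4a,7,8,8a-tetrahydronaphthalen-2(1H)-one (trans-fused 4a-epimer of 13) | C[C@@]1(CCC=C2C)CC(=O)C=C[C@H]12
F4 | step 7 | cis-fused 5',8a'-dimethyl-4a',7'-dihydro-1'H-spiro[[1,3]dioxolane-2,2'-naphthalen]-8'(8a'H)-one (C1 ketone from 11) | C[C@@]1(C(=O)CC=C2C)CC3(OCCO3)C=C[C@@H]12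
F5 | step 7 | 4-methylbenzenesulfonylhydrazone of F4 | C[C@@]1(C(=NNS(=O)(=O)c3ccc(C)cc3)CC=C2C)CC4(OCCO4)C=C[C@@H]12
F6 | step 11 | 3α,4α-epoxide of 18 (oxirane across C3 and C4, C5=C6 retained) | O1[C@@H]2CC[C@]3(C)CC(=O)C(C(C)(C)O)C=C3[C@]12C
F7 | step 11 | cyclic 3α,4α-carbonate of 19 | O=C1O[C@@H]2CC[C@]3(C)CC(=O)C(C(C)(C)O)C=C3[C@]2(C)O1
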